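4 questions stand here, and one ledger serves them: where each mole of starting material, the limiting reagent, is booked at the time of reading.

- the flasks by amount of target, in percent of the starting material charged, highest first, at 3.0 h (red / ochre / amber / teal / grey / blue)
- the same order at 12 h (red / ochre / amber / teal / grey / blue)
- the amount of target, in percent of the starting material charged of the flask you put first, at 3.0 h
- the amount of target, in percent of the starting material charged of the flask you put last, at 3.0 h

| flask | starting material | free catalyst | remark | time |
|---|---|---|---|---|
| north-west | 0.27 M | 200 mM | run made earlier |  |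
| east | 2.5 M | 200 mM | run made earlier |  |
| south-west | 2 M | 190 mM | run made earlier |  |
| red | 2.0 M | 800 mM |  | 3.0 h |
| ochre | 1.0 M | 50 mM |  | 3.0 h |
| amber | 2.0 M | 200 mM |  | 3.0 h |
| teal | 3.0 M | 60 mM |  | 3.0 h |
| grey | 0.50 M | 800 mM |  | 3.0 h |
| blue | 0.50 M | 600 mM |  | 3.0 h |

| run | time / min | target / % | starting material / % |
|---|---|---|---|
| north-west | 8.00 | 2.8 | 78.4 |
| north-west | 25.0 | 16.0 | 54.7 |
| north-west | 40.0 | 29.8 | 40.4 |
| north-west | 60.0 | 46.1 | 26.7 |
| north-west | 90.0 | 63.0 | 13.8 |
| east | 20.0 | 4.5 | 88.0 |
| east | 40.0 | 8.9 | 83.3 |
| east | 50.0 | 11.1 | 80.6 |
| east | 80.0 | 17.2 | 74.5 |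
| east | 90.0 | 19.7 | 72.5 |
| south-west | 20.0 | 4.2 | 87.7 |
| south-west | 40.0 | 10.1 | 81.6 |
| south-west | 50.0 | 12.4 | 78.2 |
| south-west | 80.0 | 20.8 | 70.8 |
| south-west | 90.0 | 23.3 | 68.0 |

(readings scatter by 0.5 percentage points)



The ledger has three entries: free starting material, target, and the gap between the charge and those two, read here as catalyst intermediate. In the south-west run the gap averages 0.170 M between the second and last readings, against 190 mM of catalyst charged. Target grows meanwhile at a rate that gives a release constant of 0.0311 /min. The first north-west reading gives a binding constant of about 0.152 /M/min.

Between its last two readings, the north-west run holds on average 0.0680 M of catalyst intermediate, 0.147 M of target and 0.132 M of free catalyst. Release alone would make 0.002115 M/min of target, but the readings show 0.001521 M/min, so target is taken to rebind free catalyst. The balance of the two gives the holding constant, 1.02 M: the value of c(free catalyst)·c(target)/c(catalyst intermediate) at which the release step stands still. It is a reading from a small difference in one run, so it carries a wide scatter.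

This constant closes the books. Once starting material has been consumed, the charge stands as target plus catalyst intermediate, and the catalyst charged as free catalyst plus catalyst intermediate. For red, my reckoning then leaves 0.479 M in catalyst intermediate, so target closes at 76.0 %. Red's closing free catalyst consumes starting material with a time constant near 20.5 min, shorter than the reading time. The same closing gives 69.5 % for blue and 62.5 % for grey.

The other flasks are still open at 3.0 h, and release caps their target: amber at 55.9 %, ochre at 28.0 %, teal at 11.2 %. So I commit to red, blue, grey, amber, ochre, teal. At 12 h amber's cap of 224 % exceeds its charge, and with a quarter of red's catalyst amber should lead. Teal's cap of 44.7 % keeps it last, and ochre's place stays open.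

The forecast gives red > blue > grey > amber > ochre > teal and amber > red > blue > ochre > grey > teal, with 75 % (66 % to 90 %) and 10 % (8.5 % to 11.5 %), holding that “Excess catalyst therefore finishes fast but holds back target”.

The flask gives red > blue > grey > amber > ochre > teal at 3.0 h and amber > red > ochre > blue > grey > teal at 12 h, with red at 76.2 % and teal at 10.7 %. Red holds 59.4 % of its catalyst as catalyst intermediate at 3.00 h, where the closing reckoned 59.9 %.

    catalyst intermediate ⇌ free catalyst + target (K = 1.05 M, k = 5.40 × 10⁻⁴ /s)
    starting material + free catalyst → catalyst intermediate (k = 0.00278 /M/s)

Amber's books, left open above, close by the same 1.02 M with 0.129 M in catalyst intermediate, which is 64.7 % of its catalyst, and target at 93.5 %. At 30.0 h amber stands at 93.6 % target, with 64.1 % of its catalyst as catalyst intermediate.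

The runs come from a simulation for substances that don't exist; the scatter is artificial.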